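**Plan**
- Retrosynthesis: after removing the protecting groups, the C2 O-methyl group and the oxidation level of C1 (CO2H back to CH2O-PMB), the benzene ring A is cut at C1–C2, C5–C6 and C2–C3. This gives a chiral diazo enone (C2 to C5 plus the side chain) and an aryloxyalkyne (C1, C6, the ether oxygen and all of ring B).
- Enabling feature: ring A has oxygen on C2 and C6 on either side of the carboxyl carbon C1, and the carbinol chain on C3 next to C2. This is the 2-carbon-substituted resorcinol monoether that a vinylketene/ynol ether benzannulation produces (ketene carbon becomes C2–OH, alkyne carbons become C1 and C6–OAr).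
- Forward: fragment A (diazo enone 12) comes from D-leucine in six steps. Fragment B (ynol ether 24) comes from an ortho-vanillin-type aldehyde in seven steps; its future diaryl ether oxygen is vinylated with trichloroethylene, so no aryl–oxygen coupling is needed.
- Ring B is bought as an arene. Ring A is the only ring formed (step 14). O-Methylation, PMB removal, two-stage oxidation to the acid, deallylation and desilylation then finish the synthesis.
- Stereochemistry: the single R centre comes from D-leucine (hydroxy-deamination with retention) and is carried as a TBS ether that lies outside the reacting π-system of the key step.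

Key step: step 14

Abbreviations: TBS = tert-butyldimethylsilyl; PMB = 4-methoxybenzyl; TIPS = triisopropylsilyl; ArB = 2-(allyloxy)-6-[(TBS-oxy)methyl]-4-methylphenyl. Ring A is numbered as in the target (C1 carboxyl carbon, C2 OMe, C3 carbinol chain, C6 aryloxy).

Remark: aldehyde 13 is taken as a purchasable compound; should it be unavailable, it is the one-step MgCl2/Et3N/paraformaldehyde ortho-formylation product of creosol.

**Fragment A**

Step 1
Reactants: 1 D-leucine
Product: 4 (R)-2-hydroxy-4-methylpentanoic acid, via diazonium carboxylate 2 (not isolated), via α-lactone 3 (not isolated)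
Conditions: NaNO2, 1 M H2SO4, H2O, 0 °C to rt
Reagents that add atoms: water, O
Why: Diazotizing hydroxy-deamination of an α-amino acid: the carboxylate of diazonium 2 displaces N2 with inversion to give α-lactone 3 and water reopens it with a second inversion, so the net result is retention and the R centre of D-leucine becomes the R carbinol centre of the target.

Step 2
Reactants: 4 (R)-2-hydroxy-4-methylpentanoic acid
Product: 5 methyl (R)-2-hydroxy-4-methylpentanoate
Conditions: MeOH, H2SO4 (cat.), reflux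
Reagents that add atoms: methanol, CO
Why: Fischer esterification in excess methanol does not touch the α-stereocentre and gives an ester that can be reduced to the aldehyde level.

Step 3
Reactants: 5 methyl (R)-2-hydroxy-4-methylpentanoate
Product: 6 methyl (R)-2-(TBS-oxy)-4-methylpentanoate
Conditions: TBSCl, imidazole, DMF, rt
Reagents that add atoms: tert-butyldimethylsilyl chloride, CC(C)(C)[Si](C)(C)Cl
Why: Corey silylation protects the secondary alcohol as a TBS ether that should withstand the hydride, ylide, amide base, light and oxidants used later.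

Step 4
Reactants: 6 methyl (R)-2-(TBS-oxy)-4-methylpentanoate
Product: 8 (R)-2-(TBS-oxy)-4-methylpentanal, via aluminium hemiacetal 7 (not isolated)
Conditions: i-Bu2AlH, CH2Cl2, −78 °C; MeOH, then aqueous potassium sodium tartrate
Reagents that add atoms: none
Why: Partial ester reduction with i-Bu2AlH at −78 °C stops at tetrahedral aluminium hemiacetal 7, which releases the aldehyde only on work-up; this is the usual route to configurationally stable α-silyloxy aldehydes.

Step 5
Reactants: 8 (R)-2-(TBS-oxy)-4-methylpentanal; 9 1-(triphenyl-λ5-phosphanylidene)propan-2-one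
Product: 10 (R,E)-5-(TBS-oxy)-7-methyloct-3-en-2-one
Conditions: CH2Cl2, rt to 40 °C
Reagents that add atoms: none
Why: Wittig olefination with the stabilized acetonyl ylide is E-selective and runs under neutral conditions that should not epimerize the α-silyloxy aldehyde.

Step 6
Reactants: 10 (R,E)-5-(TBS-oxy)-7-methyloct-3-en-2-one
Product: 12 (R,E)-5-(TBS-oxy)-1-diazo-7-methyloct-3-en-2-one, via trifluoroacetyl diketone 11 (not isolated)
Conditions: LiN(SiMe3)2, THF, −78 °C; CF3CO2CH2CF3; 5% HCl wash; then MsN3, Et3N, H2O, MeCN, rt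
Reagents that add atoms: methanesulfonyl azide, CS(=O)(=O)N=[N+]=[N-]
Why: Danheiser detrifluoroacetylative diazo transfer: kinetic deprotonation at the methyl group and Claisen acylation give activated diketone 11, to which mesyl azide transfers N2 with loss of the trifluoroacetyl group; this is the standard entry to diazomethyl enones, which cannot be made by direct diazo transfer.

**Fragment B**

Step 7
Reactants: 13 2-hydroxy-3-methoxy-5-methylbenzaldehyde
Product: 14 2,3-dihydroxy-5-methylbenzaldehyde
Conditions: BBr3, CH2Cl2, −78 to 0 °C; H2O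
Reagents that add atoms: none
Why: BBr3 demethylation of an aryl methyl ether (borane complexation, then bromide attack on the methyl group) is routine for ortho-vanillin-type aldehydes and returns the formyl group intact after aqueous work-up.

Step 8
Reactants: 14 2,3-dihydroxy-5-methylbenzaldehyde
Product: 15 3-(allyloxy)-2-hydroxy-5-methylbenzaldehyde
Conditions: NaH (2.1 equiv), DMSO, rt; allyl bromide (1.0 equiv); then 1 M HCl
Reagents that add atoms: allyl bromide, C=CCBr
Why: Regioselective Williamson etherification of the doubly deprotonated catechol: the phenoxide at C3 is not conjugated to the formyl group and is the more nucleophilic, so it takes the single equivalent of allyl bromide and leaves the C2 hydroxyl free.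

Step 9
Reactants: 15 3-(allyloxy)-2-hydroxy-5-methylbenzaldehyde; 16 trichloroethylene
Product: 18 3-(allyloxy)-2-{[(E)-1,2-dichloroethenyl]oxy}-5-methylbenzaldehyde, via dichloroacetylene 17 (not isolated)
Conditions: K2CO3, DMF, 70 °C
Reagents that add atoms: none
Why: First stage of the Greene-type ynol ether synthesis: K2CO3 dehydrochlorinates 16 to dichloroacetylene 17 and the phenoxide adds to it in anti fashion to give the E-dichlorovinyl ether, which attaches the future diaryl ether oxygen to a two-carbon unit without any hindered aryl–oxygen coupling.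

Step 10
Reactants: 18 3-(allyloxy)-2-{[(E)-1,2-dichloroethenyl]oxy}-5-methylbenzaldehyde
Product: 19 [3-(allyloxy)-2-{[(E)-1,2-dichloroethenyl]oxy}-5-methylphenyl]methanol
Conditions: NaBH4, MeOH/THF, 0 °C
Reagents that add atoms: none
Why: NaBH4 reduces the aromatic aldehyde chemoselectively to the benzylic alcohol and does not touch the dichlorovinyl ether or the allyl ether.

Step 11
Reactants: 19 [3-(allyloxy)-2-{[(E)-1,2-dichloroethenyl]oxy}-5-methylphenyl]methanol
Product: 20 ArB (E)-1,2-dichlorovinyl ether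
Conditions: TBSCl, imidazole, DMF, rt
Reagents that add atoms: tert-butyldimethylsilyl chloride, CC(C)(C)[Si](C)(C)Cl
Why: Silylation of the primary benzylic alcohol removes the only acidic proton before the organolithium step and installs a group that leaves at the very end together with the side-chain TBS ether.

Step 12
Reactants: 20 ArB (E)-1,2-dichlorovinyl ether
Product: 23 3-(ArB-oxy)prop-2-yn-1-ol, via chloroalkynyl ether 21 (not isolated), via lithium acetylide 22 (not isolated)
Conditions: n-BuLi (2.3 equiv), THF, −78 °C; (CH2O)n, −78 to 0 °C; H2O; Et3N-deactivated silica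
Reagents that add atoms: paraformaldehyde (as formaldehyde), C=O
Why: Second stage of the Greene ynol ether synthesis: n-BuLi eliminates HCl to give chloroalkynyl ether 21 and then exchanges the remaining chlorine for lithium, and acetylide 22 adds to formaldehyde like any lithium acetylide (1,2-addition).

Step 13
Reactants: 23 3-(ArB-oxy)prop-2-yn-1-ol
Product: 24 1-(ArB-oxy)-3-(PMB-oxy)prop-1-yne
Conditions: NaH, PMBCl, Bu4NI (cat.), THF/DMF, 0 °C to rt
Reagents that add atoms: 4-methoxybenzyl chloride, COc1ccc(CCl)cc1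
Why: Williamson etherification under basic conditions protects the propargylic oxygen while avoiding the acid that would hydrate the ynol ether or trigger a Meyer–Schuster rearrangement.

**Union and endgame**

Step 14
Reactants: 12 (R,E)-5-(TBS-oxy)-1-diazo-7-methyloct-3-en-2-one (1.3 equiv); 24 1-(ArB-oxy)-3-(PMB-oxy)prop-1-yne
Product: 29 3-(ArB-oxy)-2-[(PMB-oxy)methyl]-6-[(R)-1-(TBS-oxy)-3-methylbutyl]phenol, via vinylketene 25 (not isolated), via vinylcyclobutenone 26 (not isolated), via dienylketene 27 (not isolated), via cyclohexadienone 28 (not isolated)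
Conditions: hν (450 W medium-pressure Hg lamp, uranium-glass filter, >340 nm), degassed acid-free CH2Cl2, rt; then toluene, 80–100 °C
Reagents that add atoms: none
Why: Light above 340 nm expels N2 from 12 and the photochemical Wolff shift of the alkenyl group gives vinylketene 25, whose carbonyl carbon (the future C2) is attacked by the oxygen-remote, nucleophilic carbon of ynol ether 24 in a [2+2] cycloaddition that forms C1–C2 and C5–C6 and gives 4-vinylcyclobutenone 26. Continued irradiation or warming opens 26 by a 4π electrocyclic reaction to dienylketene 27, and ring A then closes by a thermal disrotatory 6π electrocyclization between the ketene carbon and the alkene terminus (C2–C3) to cyclohexadienone 28, which tautomerizes to phenol 29. The closest known reaction type is the Danheiser benzannulation in its photochemical Wolff version, established for diazo enones with alkoxyalkynes, siloxyalkynes and ynamides; an aryl alkynyl ether is an alkynyl ether of intermediate donor strength and has no β-hydrogen through which the alkyne could be lost by a retro-ene reaction. No stereocentre is created, because the sp3 centres of 26 and 28 vanish on ring opening and aromatization, and the silyloxy-bearing carbon lies outside the reacting π-array and should stay R. The selectivity needed is the orientation of the ketene–alkyne union, and the polarization of the ynol ether secures it, placing the aryloxy group on C6, the PMB-oxymethyl carbon on C1 and the only free hydroxyl on C2; the allyl alkene is far less ketenophilic than the oxygen-activated alkyne, and the filter keeps the aryl ethers and the PMB group from absorbing.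

Step 15
Reactants: 29 3-(ArB-oxy)-2-[(PMB-oxy)methyl]-6-[(R)-1-(TBS-oxy)-3-methylbutyl]phenol
Product: 30 6-(ArB-oxy)-2-methoxy-3-[(R)-1-(TBS-oxy)-3-methylbutyl]benzyl 4-methoxybenzyl ether
Conditions: MeI, K2CO3, DMF, rt
Reagents that add atoms: iodomethane, CI
Why: Williamson O-methylation of the phenoxide works for di-ortho-substituted phenols, fixes the C2 methoxy group and removes the free ortho-hydroxybenzyl ether motif that could otherwise open a quinone methide pathway at the stereocentre.

Step 16
Reactants: 30 6-(ArB-oxy)-2-methoxy-3-[(R)-1-(TBS-oxy)-3-methylbutyl]benzyl 4-methoxybenzyl ether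
Product: 31 {6-(ArB-oxy)-2-methoxy-3-[(R)-1-(TBS-oxy)-3-methylbutyl]phenyl}methanol
Conditions: DDQ (1.2 equiv), CH2Cl2/pH 7 phosphate buffer, 0 °C
Reagents that add atoms: none
Why: Oxidative PMB ether cleavage with DDQ in wet buffered CH2Cl2 is selective for the p-methoxybenzyl group over allyl and silyl ethers, and any over-oxidation to the aldehyde converges on compound 32 in the next step.

Step 17
Reactants: 31 {6-(ArB-oxy)-2-methoxy-3-[(R)-1-(TBS-oxy)-3-methylbutyl]phenyl}methanol
Product: 32 6-(ArB-oxy)-2-methoxy-3-[(R)-1-(TBS-oxy)-3-methylbutyl]benzaldehyde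
Conditions: Dess–Martin periodinane, CH2Cl2, 0 °C to rt
Reagents that add atoms: none
Why: Dess–Martin oxidation takes the benzylic alcohol to the aldehyde under near-neutral conditions without over-oxidation and without affecting the silyl or allyl ethers.

Step 18
Reactants: 32 6-(ArB-oxy)-2-methoxy-3-[(R)-1-(TBS-oxy)-3-methylbutyl]benzaldehyde
Product: 33 6-(ArB-oxy)-2-methoxy-3-[(R)-1-(TBS-oxy)-3-methylbutyl]benzoic acid
Conditions: NaClO2, NaH2PO4, 2-methyl-2-butene (excess), t-BuOH/THF/H2O, 0 °C to rt
Reagents that add atoms: sodium chlorite, [Na+].[O-]Cl=O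
Why: Pinnick oxidation is the standard method for hindered 2,6-disubstituted benzaldehydes, and the excess trisubstituted alkene intercepts HOCl before it can chlorinate the electron-rich rings or the allyl ether.

Step 19
Reactants: 33 6-(ArB-oxy)-2-methoxy-3-[(R)-1-(TBS-oxy)-3-methylbutyl]benzoic acid
Product: 34 6-{2-hydroxy-6-[(TBS-oxy)methyl]-4-methylphenoxy}-2-methoxy-3-[(R)-1-(TBS-oxy)-3-methylbutyl]benzoic acid
Conditions: Pd(PPh3)4 (5 mol%), morpholine, THF, rt; dilute acid work-up
Reagents that add atoms: none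
Why: Tsuji–Trost-type deallylation: zerovalent palladium ionizes the aryl allyl ether and morpholine takes up the allyl fragment, which frees the ring B phenol (and returns any allyl ester formed from the carboxylate) without affecting the silyl ethers.

Step 20
Reactants: 34 6-{2-hydroxy-6-[(TBS-oxy)methyl]-4-methylphenoxy}-2-methoxy-3-[(R)-1-(TBS-oxy)-3-methylbutyl]benzoic acid
Product: 35 6-[2-hydroxy-6-(hydroxymethyl)-4-methylphenoxy]-3-[(R)-1-hydroxy-3-methylbutyl]-2-methoxybenzoic acid
Conditions: Bu4NF (excess), THF, 0 °C to rt; cold dilute HCl to pH 4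
Reagents that add atoms: none
Why: Fluoride-induced desilylation removes both TBS ethers under basic, non-ionizing conditions, so the electron-rich secondary benzylic alcohol should not racemize by an SN1 pathway and the target is released.

**Compound list**

1 | D-leucine, (R)-2-amino-4-methylpentanoic acid | CC(C)C[C@@H](N)C(=O)O | starting material
2 | (R)-1-carboxylato-3-methylbutane-1-diazonium (diazonium carboxylate, not isolated) | CC(C)C[C@@H]([N+]#N)C(=O)[O-] | intermediate
3 | (S)-3-(2-methylpropyl)oxiran-2-one (α-lactone, not isolated) | CC(C)C[C@@H]1OC1=O | intermediate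
4 | (R)-2-hydroxy-4-methylpentanoic acid | CC(C)C[C@@H](O)C(=O)O | intermediate
5 | methyl (R)-2-hydroxy-4-methylpentanoate | CC(C)C[C@@H](O)C(=O)OC | intermediate
6 | methyl (R)-2-(TBS-oxy)-4-methylpentanoate | CC(C)C[C@@H](O[Si](C)(C)C(C)(C)C)C(=O)OC | intermediate
7 | diisobutylaluminium hemiacetal of 6, {(2R)-2-(TBS-oxy)-1-methoxy-4-methylpentyl}oxy-diisobutylaluminium (not isolated) | CC(C)C[C@@H](O[Si](C)(C)C(C)(C)C)C(OC)O[Al](CC(C)C)CC(C)C | intermediate
8 | (R)-2-(TBS-oxy)-4-methylpentanal | CC(C)C[C@@H](O[Si](C)(C)C(C)(C)C)C=O | intermediate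
9 | 1-(triphenyl-λ5-phosphanylidene)propan-2-one | CC(=O)C=P(c1ccccc1)(c1ccccc1)c1ccccc1 | starting material
10 | (R,E)-5-(TBS-oxy)-7-methyloct-3-en-2-one | CC(=O)/C=C/[C@H](O[Si](C)(C)C(C)(C)C)CC(C)C | intermediate
11 | (R,E)-7-(TBS-oxy)-1,1,1-trifluoro-9-methyldec-5-ene-2,4-dione (not isolated) | O=C(CC(=O)C(F)(F)F)/C=C/[C@H](O[Si](C)(C)C(C)(C)C)CC(C)C | intermediate
12 | (R,E)-5-(TBS-oxy)-1-diazo-7-methyloct-3-en-2-one | [N-]=[N+]=CC(=O)/C=C/[C@H](O[Si](C)(C)C(C)(C)C)CC(C)C | intermediate
13 | 2-hydroxy-3-methoxy-5-methylbenzaldehyde | COc1cc(C)cc(C=O)c1O | starting material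
14 | 2,3-dihydroxy-5-methylbenzaldehyde | Cc1cc(O)c(O)c(C=O)c1 | intermediate
15 | 3-(allyloxy)-2-hydroxy-5-methylbenzaldehyde | C=CCOc1cc(C)cc(C=O)c1O | intermediate
16 | trichloroethylene | ClC=C(Cl)Cl | starting material
17 | dichloroacetylene (not isolated) | ClC#CCl | intermediate
18 | 3-(allyloxy)-2-{[(E)-1,2-dichloroethenyl]oxy}-5-methylbenzaldehyde | C=CCOc1cc(C)cc(C=O)c1O/C(Cl)=C\Cl | intermediate
19 | [3-(allyloxy)-2-{[(E)-1,2-dichloroethenyl]oxy}-5-methylphenyl]methanol | C=CCOc1cc(C)cc(CO)c1O/C(Cl)=C\Cl | intermediate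
20 | ArB (E)-1,2-dichlorovinyl ether, tert-butyl{[3-(allyloxy)-2-{[(E)-1,2-dichloroethenyl]oxy}-5-methylbenzyl]oxy}dimethylsilane | C=CCOc1cc(C)cc(CO[Si](C)(C)C(C)(C)C)c1O/C(Cl)=C\Cl | intermediate
21 | ArB chloroethynyl ether (not isolated) | C=CCOc1cc(C)cc(CO[Si](C)(C)C(C)(C)C)c1OC#CCl | intermediate
22 | [(ArB-oxy)ethynyl]lithium (not isolated) | [Li]C#COc1c(OCC=C)cc(C)cc1CO[Si](C)(C)C(C)(C)C | intermediate
23 | 3-(ArB-oxy)prop-2-yn-1-ol | C=CCOc1cc(C)cc(CO[Si](C)(C)C(C)(C)C)c1OC#CCO | intermediate
24 | 1-(ArB-oxy)-3-(PMB-oxy)prop-1-yne | C=CCOc1cc(C)cc(CO[Si](C)(C)C(C)(C)C)c1OC#CCOCc1ccc(OC)cc1 | intermediate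
25 | (R,E)-5-(TBS-oxy)-7-methylocta-1,3-dien-1-one (vinylketene, not isolated) | O=C=C/C=C/[C@H](O[Si](C)(C)C(C)(C)C)CC(C)C | intermediate
26 | 3-(ArB-oxy)-2-[(PMB-oxy)methyl]-4-[(R,E)-3-(TBS-oxy)-5-methylhex-1-en-1-yl]cyclobut-2-en-1-one (ring carbon C4 unassigned, not isolated) | O=C1C(COCc2ccc(OC)cc2)=C(Oc2c(OCC=C)cc(C)cc2CO[Si](C)(C)C(C)(C)C)C1/C=C/[C@H](O[Si](C)(C)C(C)(C)C)CC(C)C | intermediate
27 | (R,3E,5E)-3-(ArB-oxy)-2-[(PMB-oxy)methyl]-7-(TBS-oxy)-9-methyldeca-1,3,5-trien-1-one (dienylketene, not isolated) | O=C=C(COCc1ccc(OC)cc1)/C(Oc1c(OCC=C)cc(C)cc1CO[Si](C)(C)C(C)(C)C)=C\C=C\[C@H](O[Si](C)(C)C(C)(C)C)CC(C)C | intermediate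
28 | 3-(ArB-oxy)-2-[(PMB-oxy)methyl]-6-[(R)-1-(TBS-oxy)-3-methylbutyl]cyclohexa-2,4-dien-1-one (ring carbon C6 unassigned, not isolated) | O=C1C(COCc2ccc(OC)cc2)=C(Oc2c(OCC=C)cc(C)cc2CO[Si](C)(C)C(C)(C)C)C=CC1[C@H](O[Si](C)(C)C(C)(C)C)CC(C)C | intermediate
29 | 3-(ArB-oxy)-2-[(PMB-oxy)methyl]-6-[(R)-1-(TBS-oxy)-3-methylbutyl]phenol | Oc1c([C@H](O[Si](C)(C)C(C)(C)C)CC(C)C)ccc(Oc2c(OCC=C)cc(C)cc2CO[Si](C)(C)C(C)(C)C)c1COCc1ccc(OC)cc1 | intermediate
30 | 6-(ArB-oxy)-2-methoxy-3-[(R)-1-(TBS-oxy)-3-methylbutyl]benzyl 4-methoxybenzyl ether | COc1c([C@H](O[Si](C)(C)C(C)(C)C)CC(C)C)ccc(Oc2c(OCC=C)cc(C)cc2CO[Si](C)(C)C(C)(C)C)c1COCc1ccc(OC)cc1 | intermediate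
31 | {6-(ArB-oxy)-2-methoxy-3-[(R)-1-(TBS-oxy)-3-methylbutyl]phenyl}methanol | COc1c([C@H](O[Si](C)(C)C(C)(C)C)CC(C)C)ccc(Oc2c(OCC=C)cc(C)cc2CO[Si](C)(C)C(C)(C)C)c1CO | intermediate
32 | 6-(ArB-oxy)-2-methoxy-3-[(R)-1-(TBS-oxy)-3-methylbutyl]benzaldehyde | COc1c([C@H](O[Si](C)(C)C(C)(C)C)CC(C)C)ccc(Oc2c(OCC=C)cc(C)cc2CO[Si](C)(C)C(C)(C)C)c1C=O | intermediate
33 | 6-(ArB-oxy)-2-methoxy-3-[(R)-1-(TBS-oxy)-3-methylbutyl]benzoic acid | COc1c([C@H](O[Si](C)(C)C(C)(C)C)CC(C)C)ccc(Oc2c(OCC=C)cc(C)cc2CO[Si](C)(C)C(C)(C)C)c1C(=O)O | intermediate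
34 | 6-{2-hydroxy-6-[(TBS-oxy)methyl]-4-methylphenoxy}-2-methoxy-3-[(R)-1-(TBS-oxy)-3-methylbutyl]benzoic acid | COc1c([C@H](O[Si](C)(C)C(C)(C)C)CC(C)C)ccc(Oc2c(O)cc(C)cc2CO[Si](C)(C)C(C)(C)C)c1C(=O)O | intermediate
35 | 6-[2-hydroxy-6-(hydroxymethyl)-4-methylphenoxy]-3-[(R)-1-hydroxy-3-methylbutyl]-2-methoxybenzoic acid (CNP0221397.2) | COc1c([C@H](O)CC(C)C)ccc(Oc2c(O)cc(C)cc2CO)c1C(=O)O | target

**Totals**

Total step count: 20. Longest linear sequence: 14 steps (steps 7 to 13, then 14 to 20, from aldehyde 13); fragment A adds 6 steps in parallel.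

**Steps most likely to fail**

1. Step 14. The short-lived vinylketene may dimerize, or acylate the product phenol, faster than the hindered and electronically attenuated aryloxyalkyne captures it. A brief K2CO3/MeOH treatment would cleave any aryl ester, but not cure slow capture.
Fallback (sets out from 12, returns at 30): the alkyne partner is replaced by a siloxyalkyne, a proven partner class, and the diaryl ether is made afterwards by SNAr.
Purchasable 4-methoxybenzyl propargyl ether is lithiated (n-BuLi, THF, −78 °C), oxidized to the lithium ynolate with lithium tert-butyl peroxide and O-silylated with TIPSOTf to give triisopropyl({3-[(4-methoxybenzyl)oxy]prop-1-yn-1-yl}oxy)silane F1.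
Irradiation of 12 with F1 as in step 14 should give 2-[(PMB-oxy)methyl]-6-[(R)-1-(TBS-oxy)-3-methylbutyl]-3-(TIPS-oxy)phenol F2.
MeI/K2CO3 converts it into 2-methoxy-3-[(R)-1-(TBS-oxy)-3-methylbutyl]-6-(TIPS-oxy)benzyl 4-methoxybenzyl ether F3.
One equivalent of Bu4NF at −20 °C removes the aryl silyl group selectively to leave 3-methoxy-2-[(PMB-oxy)methyl]-4-[(R)-1-(TBS-oxy)-3-methylbutyl]phenol F4.
In parallel, 2-fluoro-5-methylphenol is O-allylated (allyl bromide, K2CO3) to 2-(allyloxy)-1-fluoro-4-methylbenzene F5.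
F5 is lithiated next to fluorine (lithium 2,2,6,6-tetramethylpiperidide, THF, −78 °C) and formylated with DMF to 3-(allyloxy)-2-fluoro-5-methylbenzaldehyde F6.
SNAr of the phenoxide of F4 on the formyl-activated fluoride (K2CO3, DMF, 90 °C) gives 3-(allyloxy)-2-{3-methoxy-2-[(PMB-oxy)methyl]-4-[(R)-1-(TBS-oxy)-3-methylbutyl]phenoxy}-5-methylbenzaldehyde F7.
NaBH4 reduces it to [3-(allyloxy)-2-{3-methoxy-2-[(PMB-oxy)methyl]-4-[(R)-1-(TBS-oxy)-3-methylbutyl]phenoxy}-5-methylphenyl]methanol F8, and TBSCl/imidazole turns F8 into 30.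

2. Step 12. The lithium aryloxyacetylide may be captured sluggishly by polymeric formaldehyde, and the aryloxy propargylic alcohol may rearrange to an aryl acrylate under traces of acid during isolation.
Fallback (sets out from 20, returns at 32): the C1 carbon is introduced after the ring is built instead of on the alkyne.
Compound 20 is treated with n-BuLi as before, and acetylide 22 is simply protonated with MeOH to give the terminal ynol ether tert-butyl{[3-(allyloxy)-2-(ethynyloxy)-5-methylbenzyl]oxy}dimethylsilane F9.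
Benzannulation of F9 with 12 under the conditions of step 14 should give, with the same regiochemistry, 3-(ArB-oxy)-6-[(R)-1-(TBS-oxy)-3-methylbutyl]phenol F10, whose only free ortho position is C1.
Magnesium-mediated ortho-formylation (MgCl2, Et3N, paraformaldehyde, MeCN, reflux) then gives 6-(ArB-oxy)-2-hydroxy-3-[(R)-1-(TBS-oxy)-3-methylbutyl]benzaldehyde F11.
O-Methylation (MeI, K2CO3, DMF) converts F11 into aldehyde 32, which also saves the PMB removal and alcohol oxidation.

3. Step 6. Enolization toward the γ-carbon instead of the methyl group would erode the configuration at the silyloxy carbon or eliminate silanol, and the acylation/diazo-transfer sequence exposes the enone to base twice.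
Fallback (sets out from 8, returns at 12): the diazo group is brought in with the olefination reagent, so no enolate of the chiral enone is ever formed.
Diethyl (3-diazo-2-oxopropyl)phosphonate F12 is prepared from diethylphosphonoacetyl chloride and diazomethane.
Aldehyde 8 is condensed with F12 in a Horner–Wadsworth–Emmons reaction under Masamune–Roush conditions (LiCl, i-Pr2NEt, MeCN, rt), which should give the E-configured diazo enone 12 directly and bypass steps 5 and 6.

**Further compounds**

F1 | step 14 | triisopropyl({3-[(4-methoxybenzyl)oxy]prop-1-yn-1-yl}oxy)silane | COc1ccc(COCC#CO[Si](C(C)C)(C(C)C)C(C)C)cc1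
F2 | step 14 | 2-[(PMB-oxy)methyl]-6-[(R)-1-(TBS-oxy)-3-methylbutyl]-3-(TIPS-oxy)phenol | Oc1c([C@H](O[Si](C)(C)C(C)(C)C)CC(C)C)ccc(O[Si](C(C)C)(C(C)C)C(C)C)c1COCc1ccc(OC)cc1
F3 | step 14 | 2-methoxy-3-[(R)-1-(TBS-oxy)-3-methylbutyl]-6-(TIPS-oxy)benzyl 4-methoxybenzyl ether | COc1c([C@H](O[Si](C)(C)C(C)(C)C)CC(C)C)ccc(O[Si](C(C)C)(C(C)C)C(C)C)c1COCc1ccc(OC)cc1
F4 | step 14 | 3-methoxy-2-[(PMB-oxy)methyl]-4-[(R)-1-(TBS-oxy)-3-methylbutyl]phenol | COc1c([C@H](O[Si](C)(C)C(C)(C)C)CC(C)C)ccc(O)c1COCc1ccc(OC)cc1
F5 | step 14 | 2-(allyloxy)-1-fluoro-4-methylbenzene | C=CCOc1cc(C)ccc1F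
F6 | step 14 | 3-(allyloxy)-2-fluoro-5-methylbenzaldehyde | C=CCOc1cc(C)cc(C=O)c1F
F7 | step 14 | 3-(allyloxy)-2-{3-methoxy-2-[(PMB-oxy)methyl]-4-[(R)-1-(TBS-oxy)-3-methylbutyl]phenoxy}-5-methylbenzaldehyde | COc1c([C@H](O[Si](C)(C)C(C)(C)C)CC(C)C)ccc(Oc2c(OCC=C)cc(C)cc2C=O)c1COCc1ccc(OC)cc1
F8 | step 14 | [3-(allyloxy)-2-{3-methoxy-2-[(PMB-oxy)methyl]-4-[(R)-1-(TBS-oxy)-3-methylbutyl]phenoxy}-5-methylphenyl]methanol | COc1c([C@H](O[Si](C)(C)C(C)(C)C)CC(C)C)ccc(Oc2c(OCC=C)cc(C)cc2CO)c1COCc1ccc(OC)cc1
F9 | step 12 | tert-butyl{[3-(allyloxy)-2-(ethynyloxy)-5-methylbenzyl]oxy}dimethylsilane | C=CCOc1cc(C)cc(CO[Si](C)(C)C(C)(C)C)c1OC#C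
F10 | step 12 | 3-(ArB-oxy)-6-[(R)-1-(TBS-oxy)-3-methylbutyl]phenol | Oc1c([C@H](O[Si](C)(C)C(C)(C)C)CC(C)C)ccc(Oc2c(OCC=C)cc(C)cc2CO[Si](C)(C)C(C)(C)C)c1
F11 | step 12 | 6-(ArB-oxy)-2-hydroxy-3-[(R)-1-(TBS-oxy)-3-methylbutyl]benzaldehyde | Oc1c([C@H](O[Si](C)(C)C(C)(C)C)CC(C)C)ccc(Oc2c(OCC=C)cc(C)cc2CO[Si](C)(C)C(C)(C)C)c1C=O
F12 | step 6 | diethyl (3-diazo-2-oxopropyl)phosphonate | CCOP(=O)(OCC)CC(=O)C=[N+]=[N-]
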